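## Retrosynthetic overview
1. Target (14) ← global fluoride deprotection (aryl TBS ethers and the TMSE ester) of the protected 7-O-orsellinate 13.
2. 13 ← acylation of the tertiary C7 alcohol of azaphilone 9 with bis-TBS-orsellinoyl chloride 12.
3. 9 (pyran ring, dienedione and the C7 quaternary stereocentre) ← one Cu/(–)-sparteine/O2 operation on o-alkynylbenzaldehyde 8: 6-endo cycloisomerisation, then enantioselective hydroxylative dearomatisation.
4. 8 ← Sonogashira coupling of iodoaldehyde 4 with enynoate 7. Compound 4 comes from 2,6-dimethoxytoluene by Vilsmeier formylation, Comins ortho-iodination and BBr3 demethylation.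
5. Rings form in this order: benzene (purchased), then pyran, then carbocyclic dienedione and C7 stereocentre, then the ester.

Assumptions:
- (–)-Sparteine is assumed to deliver 7R; if 7S is obtained, switch to (+)-sparteine or its surrogate. Check by chiral HPLC.
- (E)-Pent-2-en-4-ynoic acid is assumed to be commercially available.
- The free phenols are assumed to be tolerated in the Cu step, because the enol of the 7-H azaphilone is the species that is hydroxylated.

## Route

**Step 1**
Reactants: 1 (2,6-dimethoxytoluene)
Product: 2 (2,4-dimethoxy-3-methylbenzaldehyde)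
Conditions: POCl3, DMF, 0 → 60 °C; aqueous NaOAc workup
Reagents that add atoms: DMF, CN(C)C=O (supplies the CHO group)
Why: Vilsmeier formylation (electrophilic aromatic substitution) occurs at C3, which is ortho to one OMe and para to the other.

**Step 2**
Reactants: 2
Product: 3 (6-iodo-2,4-dimethoxy-3-methylbenzaldehyde)
Conditions: LiN(Me)CH2CH2NMe2 (from Me2NCH2CH2NHMe + n-BuLi), THF, –20 °C; then n-BuLi, –20 → 0 °C; then I2, –78 °C
Reagents that add atoms: I2, II
Why: Comins in-situ α-amino-alkoxide directed ortho-lithiation is directed to the only free position ortho to the aldehyde (C6); the iodide is then installed, and the aldehyde is released on workup.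

**Step 3**
Reactants: 3
Product: 4 (6-iodo-2,4-dihydroxy-3-methylbenzaldehyde)
Conditions: BBr3 (4 equiv), CH2Cl2, –78 °C → rt
Reagents that add atoms: none
Why: BBr3 cleaves both aryl methyl ethers (Lewis-acid O-demethylation, assisted by chelation to the aldehyde), and the aryl C–I bond and CHO survive.

**Step 4**
Reactants: 5 ((E)-pent-2-en-4-ynoic acid) and 6 (2-(trimethylsilyl)ethanol)
Product: 7 (2-(trimethylsilyl)ethyl (E)-pent-2-en-4-ynoate)
Conditions: EDC·HCl, DMAP, CH2Cl2, 0 °C → rt
Reagents that add atoms: none (the alcohol 6 is a listed reactant)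
Why: Steglich esterification gives an ester that is later removed by fluoride together with the silyl ethers, and the E alkene is untouched.

**Step 5**
Reactants: 4 and 7
Product: 8 (2-(trimethylsilyl)ethyl (E)-5-(2-formyl-3,5-dihydroxy-4-methylphenyl)pent-2-en-4-ynoate)
Conditions: Pd(PPh3)2Cl2 (5 mol %), CuI (10 mol %), Et3N, DMF, rt
Reagents that add atoms: none
Why: Sonogashira coupling of the aryl iodide, activated by the ortho-CHO, with the terminal alkyne gives the o-alkynylbenzaldehyde with the E-enoate side chain intact.

**Step 6**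
Reactants: 8
Product: 9 (2-(trimethylsilyl)ethyl (E)-3-[(7R)-7-hydroxy-7-methyl-6,8-dioxo-7,8-dihydro-6H-isochromen-3-yl]acrylate)
Conditions: Cu(OAc)2 (1.1 equiv), (–)-sparteine (1.2 equiv), O2 (1 atm), CH2Cl2, rt
Reagents that add atoms: O2, O=O (one O atom becomes the C7–OH)
Why: Cu(II) promotes 6-endo-dig cycloisomerisation of the aldehyde oxygen onto the alkyne to give the pyran, and the resulting 7-H azaphilone β-diketone enol is hydroxylated at C7 by O2 within the chiral Cu-sparteine complex. This is an enantioselective hydroxylative dearomatisation and it sets the C7 stereocentre (R).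

**Step 7**
Reactants: 10 (orsellinic acid)
Product: 11 (2,4-bis(tert-butyldimethylsilyloxy)-6-methylbenzoic acid)
Conditions: TBSCl (3.3 equiv), imidazole, DMF, rt; then AcOH/THF/H2O, rt
Reagents that add atoms: TBSCl, CC(C)(C)[Si](C)(C)Cl
Why: Exhaustive silylation also forms the silyl ester, which is hydrolysed selectively and much faster than the hindered aryl silyl ethers, giving the free acid.

**Step 8**
Reactants: 11
Product: 12 (2,4-bis(TBSO)-6-methylbenzoyl chloride)
Conditions: Ghosez reagent, CH2Cl2, 0 °C → rt; concentrate and use crude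
Reagents that add atoms: 1-chloro-N,N,2-trimethylprop-1-en-1-amine, CC(C)=C(Cl)N(C)C (supplies Cl)
Why: Neutral acid-chloride formation avoids the HCl that would cleave the aryl TBS ethers.

**Step 9**
Reactants: 9 and 12
Product: 13 (protected mitorubrinic acid TMSE ester)
Conditions: 12 (3 equiv), DMAP (0.5 equiv), pyridine, CH2Cl2, 0 → 40 °C
Reagents that add atoms: none (acid chloride 12 is a listed reactant)
Why: DMAP-catalysed O-acylation (acyl-pyridinium) of the tertiary alcohol; C7 is quaternary with no α-H, so the stereocentre cannot epimerise.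

**Step 10**
Reactants: 13
Product: 14 (mitorubrinic acid)
Conditions: TBAF·3H2O (4 equiv), AcOH (4 equiv), THF, 0 °C → rt; then mild acidic workup (pH ~3)
Reagents that add atoms: none (hydrogen only)
Why: Buffered fluoride removes both aryl TBS ethers and, by β-silyl elimination of ethylene and Me3SiF, the TMSE ester to give the free acid; the C7 ester and the azaphilone survive the buffered conditions.

## Compound list
1 | 2,6-dimethoxytoluene | COc1cccc(OC)c1C | starting material
2 | 2,4-dimethoxy-3-methylbenzaldehyde | COc1ccc(C=O)c(OC)c1C | intermediate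
3 | 6-iodo-2,4-dimethoxy-3-methylbenzaldehyde | COc1cc(I)c(C=O)c(OC)c1C | intermediate
4 | 6-iodo-2,4-dihydroxy-3-methylbenzaldehyde | Cc1c(O)cc(I)c(C=O)c1O | intermediate
5 | (E)-pent-2-en-4-ynoic acid | OC(=O)/C=C/C#C | starting material
6 | 2-(trimethylsilyl)ethanol | C[Si](C)(C)CCO | starting material
7 | 2-(trimethylsilyl)ethyl (E)-pent-2-en-4-ynoate | C[Si](C)(C)CCOC(=O)/C=C/C#C | intermediate
8 | TMSE (E)-5-(2-formyl-3,5-dihydroxy-4-methylphenyl)pent-2-en-4-ynoate | C[Si](C)(C)CCOC(=O)/C=C/C#Cc1cc(O)c(C)c(O)c1C=O | intermediate
9 | TMSE (E)-3-[(7R)-7-hydroxy-7-methyl-6,8-dioxo-isochromen-3-yl]acrylate | O[C@]1(C)C(=O)C=C2C=C(/C=C/C(=O)OCC[Si](C)(C)C)OC=C2C1=O | intermediate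
10 | orsellinic acid (2,4-dihydroxy-6-methylbenzoic acid) | Cc1cc(O)cc(O)c1C(=O)O | starting material
11 | 2,4-bis(TBSO)-6-methylbenzoic acid | Cc1cc(O[Si](C)(C)C(C)(C)C)cc(O[Si](C)(C)C(C)(C)C)c1C(=O)O | intermediate
12 | 2,4-bis(TBSO)-6-methylbenzoyl chloride | Cc1cc(O[Si](C)(C)C(C)(C)C)cc(O[Si](C)(C)C(C)(C)C)c1C(=O)Cl | intermediate
13 | protected mitorubrinic acid (7R; bis-TBS orsellinate, TMSE ester) | Cc1cc(O[Si](C)(C)C(C)(C)C)cc(O[Si](C)(C)C(C)(C)C)c1C(=O)O[C@]1(C)C(=O)C=C2C=C(/C=C/C(=O)OCC[Si](C)(C)C)OC=C2C1=O | intermediate
14 | mitorubrinic acid | Cc1cc(O)cc(O)c1C(=O)O[C@]1(C)C(=O)C=C2C=C(/C=C/C(=O)O)OC=C2C1=O | target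

## Totals
Total steps: 10. Longest linear sequence: 7 (steps 1, 2, 3, 5, 6, 9, 10).

## Three steps most likely to fail
1. **Step 6 (Cu/sparteine cycloisomerisation and dearomatisation).** The electron-poor enynoate may favour 5-exo over 6-endo closure, and the ee may be modest.
   Fallback: hydroxylate the 7-H azaphilone enol enzymatically with an FAD-dependent azaphilone monooxygenase (AzaH/TropB type), which gives the (R)-7-OH directly.
2. **Step 9 (acylation of the hindered tertiary alcohol with a 2,6-disubstituted acid chloride).**
   Fallback: skip 9 and do a hypervalent-iodine or Pb(OAc)4 dearomatisation of the cyclised precursor in the presence of acid 11. This gives racemic 7-acyloxy azaphilone 13 directly, and the enantiomers are then separated by preparative chiral HPLC.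
3. **Step 10 (fluoride deprotection of an azaphilone).** Basic fluoride may open the pyran or cleave the C7 ester.
   Fallback: re-route with a tert-butyl ester in place of the TMSE ester. Remove the aryl TBS ethers first with HF·pyridine at 0 °C, then the t-Bu ester with TFA/CH2Cl2, avoiding basic fluoride entirely.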